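**Retrosynthetic overview**

1. The target is a tetramer (units 1 to 4 from the top; ring letters A, C, B as usual for flavans). The last operations are hydrogenolysis of 22 benzyl ethers and a 2+2 Friedel–Crafts coupling that forms C4(unit 2)–C8(unit 3).
2. All rings of units 1, 2 and 4, the gallate ring and both aryl rings of unit 3 come intact from epigallocatechin, epicatechin, gallic acid derivatives and a phloroglucinol ether. The only ring built is the pyran ring C of unit 3 (O1, C2, C3, C4, C4a, C8a), and it is closed after all the others exist.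
3. Enabling feature: in that ring O1–C8a–C4a–C4 is the skeleton of an o-quinone methide with C4 at the aldehyde (acetal) oxidation level, and C2–C3, which carries the 2-aryl and 3-O-galloyl groups cis, is a (Z)-styryl gallate. A [4+2] union of the two closes the ring with the ester already in place and leaves a leaving group at C4.
4. Disconnections at the key step: O1–C2 and C3–C4 (hetero-Diels–Alder), then C4(unit 3)–C8(unit 4) in the same flask, trans to the 3-ester.
5. Order of ring formation: no ring is closed before the key step; ring C of unit 3 is the single and last ring closure.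

Key step: step 9

Assumption: C4 of the 4-methoxy intermediate of the key step is drawn 3,4-trans (the epimer expected after acid-mediated equilibration); both C4 epimers give the same cation in the second stage, so this centre does not affect the outcome.

**Route**

Step 1
Reactants: 1 3,4,5-tris(benzyloxy)benzaldehyde
Product: 2 1,2,3-tris(benzyloxy)-5-ethynylbenzene
Conditions: dimethyl (1-diazo-2-oxopropyl)phosphonate, K2CO3, MeOH/THF, 0 °C to rt
Reagents that add atoms: dimethyl (1-diazo-2-oxopropyl)phosphonate, COP(=O)(OC)C(=[N+]=[N-])C(C)=O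
Why: Seyferth–Gilbert homologation in its Ohira–Bestmann form should turn the aryl aldehyde into the terminal alkyne through a diazomethylphosphonate anion and a vinylidene 1,2-shift under mild base that benzyl ethers tolerate, and no stereocenter is formed.

Step 2
Reactants: 2 1,2,3-tris(benzyloxy)-5-ethynylbenzene; 3 3,4,5-tris(benzyloxy)benzoic acid
Product: 4 (Z)-2-[3,4,5-tris(benzyloxy)phenyl]ethenyl 3,4,5-tris(benzyloxy)benzoate
Conditions: [RuCl2(p-cymene)]2 (2 mol%), P(4-ClC6H4)3, DMAP, toluene, 60 °C
Reagents that add atoms: none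
Why: Ruthenium-catalysed anti-Markovnikov addition of a carboxylic acid to a terminal aryl alkyne (hydro-oxycarbonylation through a ruthenium vinylidene) should give the (Z)-enol ester selectively, and this alkene geometry is the stored form of the later 2,3-cis relationship.

Step 3
Reactants: 5 3,5-bis(benzyloxy)phenol
Product: 6 2,4-bis(benzyloxy)-6-hydroxybenzaldehyde
Conditions: (CH2O)n, MgCl2, Et3N, MeCN, reflux; aq HCl work-up
Reagents that add atoms: formaldehyde (as paraformaldehyde), C=O
Why: In the magnesium-mediated ortho-formylation (Casnati–Skattebøl reaction) formaldehyde is delivered within the magnesium phenoxide only to a carbon ortho to the free hydroxyl, so the future C4 and the one free phenol that becomes O1 should end up adjacent while the position between the two benzyloxy groups stays untouched.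

Step 4
Reactants: 7 (−)-epicatechin
Product: 8 5,7,3',4'-tetra-O-benzyl-(−)-epicatechin
Conditions: BnBr (4.4 equiv), K2CO3, DMF, 0 °C to rt
Reagents that add atoms: benzyl bromide, BrCc1ccccc1
Why: Williamson etherification with K2CO3 should alkylate the four acidic phenols and leave the secondary 3-hydroxyl free, and the mild base at low temperature should not epimerise C2, so the 2R,3R centres are carried over unchanged.

Step 5
Reactants: 9 (−)-epigallocatechin
Product: 10 5,7,3',4',5'-penta-O-benzyl-(−)-epigallocatechin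
Conditions: BnBr (5.5 equiv), K2CO3, DMF, 0 °C to rt, argon
Reagents that add atoms: benzyl bromide, BrCc1ccccc1
Why: The same phenol-selective Williamson etherification, run with exclusion of air to protect the pyrogallol ring, should give the pentabenzyl ether with the 3-hydroxyl free and the 2R,3R centres untouched.

Step 6
Reactants: 10 5,7,3',4',5'-penta-O-benzyl-(−)-epigallocatechin
Product: 11 4β-(2-ethoxyethoxy)-5,7,3',4',5'-penta-O-benzyl-epigallocatechin
Conditions: DDQ (2 equiv), 2-ethoxyethanol, CH2Cl2, rt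
Reagents that add atoms: 2-ethoxyethanol, CCOCCO
Why: DDQ removes hydride from the C4 methylene activated by the 5,7-dibenzyloxy ring and the cation is captured by the alcohol from the β face, away from the cis 2-aryl and 3-hydroxyl groups (benzylic oxidative etherification), so the new C4 centre should be 3,4-trans.

Step 7
Reactants: 11 4β-(2-ethoxyethoxy)-5,7,3',4',5'-penta-O-benzyl-epigallocatechin; 10 5,7,3',4',5'-penta-O-benzyl-(−)-epigallocatechin
Product: 12 deca-O-benzyl-epigallocatechin-(4β→8)-epigallocatechin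
Conditions: 10 (4 equiv), TMSOTf (cat.), CH2Cl2, −78 °C
Reagents that add atoms: none
Why: TMSOTf ionises the C4 ether to the flavan-4-yl cation, which is attacked in a Friedel–Crafts alkylation by C8 of the excess nucleophile 10, its most reactive ring position, from the β face opposite the cis 2-aryl and 3-hydroxyl groups, which should set the 4β (3,4-trans) interflavan centre.

Step 8
Reactants: 12 deca-O-benzyl-epigallocatechin-(4β→8)-epigallocatechin
Product: 13 4β-(2-ethoxyethoxy) derivative of 12 at C4 of the lower unit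
Conditions: DDQ (2 equiv), 2-ethoxyethanol, CH2Cl2, rt
Reagents that add atoms: 2-ethoxyethanol, CCOCCO
Why: The same DDQ oxidative etherification should occur at the only remaining benzylic methylene (C4 of the lower unit), because the C4–H of the upper unit is a diarylmethine flanked by four ortho substituents that cannot reach a planar cation, and the alcohol again enters trans to the 3-hydroxyl.

Step 9
Reactants: 6 2,4-bis(benzyloxy)-6-hydroxybenzaldehyde; 4 (Z)-2-[3,4,5-tris(benzyloxy)phenyl]ethenyl 3,4,5-tris(benzyloxy)benzoate; 8 5,7,3',4'-tetra-O-benzyl-(−)-epicatechin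
Product: 17 5,7,3',4',5'-penta-O-benzyl-3-O-(tri-O-benzylgalloyl)epigallocatechin-(4β→8)-5,7,3',4'-tetra-O-benzylepicatechin, via dimethyl acetal 14 (not isolated), via methoxy o-quinone methide 15 (not isolated), via 4β-methoxyflavan gallate 16 (not isolated)
Conditions: (a) 6 added slowly to 4 (1.5 equiv), HC(OMe)3 (1.2 equiv), enantiopure 3,3'-bis(2,4,6-triisopropylphenyl)-1,1'-binaphthyl-2,2'-diyl N-triflylphosphoramide (10 mol%), CH2Cl2, −40 to −20 °C, then volatiles removed; (b) 8 (3 equiv), TMSOTf (cat.), CH2Cl2, −78 °C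
Reagents that add atoms: none
Why: Proposed new method: the acid converts 6 through acetal 14 into the methoxy o-quinone methide 15, held as its O-protonated oxocarbenium ion by a hydrogen bond from the phenol to the bulky chiral anion, and this 1-oxadiene (O1=C8a–C4a=C4) adds the C2=C3 bond of 4 in an asynchronous inverse-electron-demand hetero-Diels–Alder reaction in which the acyloxy-bearing carbon bonds to C4 and O1 closes on the benzylic carbon, whose developing charge is taken up by the tris(benzyloxy)phenyl ring. The closest known reaction types are the Sc(OTf)3-catalysed three-component chroman synthesis from salicylaldehydes, trimethyl orthoformate and styrenes and the chiral Brønsted acid catalysed [4+2] cycloadditions of o-quinone methides formed in situ, and what is new is the β-acyloxystyrene as 2π partner under intermolecular enantiocontrol. Ring C of unit 3 is closed in the intermolecular [4+2] mode, C3–C4 and O1–C2 being formed in one event to give the six-membered pyran. C2 and C3 are set cis by suprafacial addition to the (Z)-alkene and in the absolute 2R,3R sense by the chiral anion (the catalyst antipode that gives this sense is taken), whereas C4 is set in stage (b), where TMSOTf ionises the 4-methoxy group of 16 and C8 of 8 attacks the cation anti to the 3-acyloxy group, which shields the α face together with the cis 2-aryl group and can bridge as an acyloxonium ion, so that the 4β (3,4-trans) bond should result. The step needs the regiochemistry C4 to C3 and O1 to C2, secured by the weakly donating aroyl ester that leaves the aryl group in control of alkene polarity, a single mode of ring closure, secured because only one of the two oxygens ortho to the aldehyde carbon of 6 is a free phenol, and C8 over C6 attack on 8, the innate preference of 5,7-dibenzyloxyflavans reinforced by the excess of 8.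

Step 10
Reactants: 17 5,7,3',4',5'-penta-O-benzyl-3-O-(tri-O-benzylgalloyl)epigallocatechin-(4β→8)-5,7,3',4'-tetra-O-benzylepicatechin; 13 4β-(2-ethoxyethoxy) derivative of 12 at C4 of the lower unit
Product: 18 22-fold O-benzylated tetramer (benzyl ether of the target at every phenol)
Conditions: 17 (1.5 equiv), TMSOTf (cat.), CH2Cl2, −40 °C
Reagents that add atoms: none
Why: Friedel–Crafts coupling of the dimeric flavan-4-yl cation from 13 with 17, whose only free C8 position (ring A of unit 3) is its most nucleophilic carbon, should form the last interflavan bond with 4β configuration by attack anti to the cis 2-aryl and 3-hydroxyl groups of unit 2.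

Step 11
Reactants: 18 22-fold O-benzylated tetramer
Product: 19 target
Conditions: H2 (1 atm), Pd(OH)2/C, THF/MeOH/H2O, rt
Reagents that add atoms: none
Why: Hydrogenolysis over Pd(OH)2/C should cleave all 22 benzyl ethers under neutral conditions that leave the gallate ester, the interflavan bonds and every stereocenter untouched.

**Compound list**

1 | 3,4,5-tris(benzyloxy)benzaldehyde | O=Cc1cc(OCc2ccccc2)c(OCc2ccccc2)c(OCc2ccccc2)c1 | starting material
2 | 1,2,3-tris(benzyloxy)-5-ethynylbenzene | C#Cc1cc(OCc2ccccc2)c(OCc2ccccc2)c(OCc2ccccc2)c1 | intermediate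
3 | 3,4,5-tris(benzyloxy)benzoic acid | OC(=O)c1cc(OCc2ccccc2)c(OCc2ccccc2)c(OCc2ccccc2)c1 | starting material
4 | (Z)-2-[3,4,5-tris(benzyloxy)phenyl]ethenyl 3,4,5-tris(benzyloxy)benzoate | O=C(O/C=C\c1cc(OCc2ccccc2)c(OCc2ccccc2)c(OCc2ccccc2)c1)c1cc(OCc2ccccc2)c(OCc2ccccc2)c(OCc2ccccc2)c1 | intermediate
5 | 3,5-bis(benzyloxy)phenol | Oc1cc(OCc2ccccc2)cc(OCc2ccccc2)c1 | starting material
6 | 2,4-bis(benzyloxy)-6-hydroxybenzaldehyde | O=Cc1c(O)cc(OCc2ccccc2)cc1OCc1ccccc1 | intermediate
7 | (−)-epicatechin, (2R,3R) | O[C@@H]1Cc2c(O)cc(O)cc2O[C@@H]1c1ccc(O)c(O)c1 | starting material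
8 | 5,7,3',4'-tetra-O-benzyl-(−)-epicatechin, (2R,3R), 3-OH free | O[C@@H]1Cc2c(OCc3ccccc3)cc(OCc3ccccc3)cc2O[C@@H]1c1ccc(OCc2ccccc2)c(OCc2ccccc2)c1 | intermediate
9 | (−)-epigallocatechin, (2R,3R) | O[C@@H]1Cc2c(O)cc(O)cc2O[C@@H]1c1cc(O)c(O)c(O)c1 | starting material
10 | 5,7,3',4',5'-penta-O-benzyl-(−)-epigallocatechin, (2R,3R), 3-OH free | O[C@@H]1Cc2c(OCc3ccccc3)cc(OCc3ccccc3)cc2O[C@@H]1c1cc(OCc2ccccc2)c(OCc2ccccc2)c(OCc2ccccc2)c1 | intermediate
11 | 4β-(2-ethoxyethoxy)-5,7,3',4',5'-penta-O-benzyl-epigallocatechin, (2R,3R,4S), ether trans to 3-OH | CCOCCO[C@H]1c2c(OCc3ccccc3)cc(OCc3ccccc3)cc2O[C@H](c2cc(OCc3ccccc3)c(OCc3ccccc3)c(OCc3ccccc3)c2)[C@@H]1O | intermediate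
12 | deca-O-benzyl-epigallocatechin-(4β→8)-epigallocatechin, all phenols benzylated, both 3-OH free | C1c2c(OCc3ccccc3)cc(OCc3ccccc3)c([C@H]3c4c(OCc5ccccc5)cc(OCc5ccccc5)cc4O[C@H](c4cc(OCc5ccccc5)c(OCc5ccccc5)c(OCc5ccccc5)c4)[C@@H]3O)c2O[C@H](c2cc(OCc3ccccc3)c(OCc3ccccc3)c(OCc3ccccc3)c2)[C@@H]1O | intermediate
13 | 12 carrying a 4β-(2-ethoxyethoxy) group at C4 of the lower unit, trans to its 3-OH | CCOCCO[C@H]1c2c(OCc3ccccc3)cc(OCc3ccccc3)c([C@H]3c4c(OCc5ccccc5)cc(OCc5ccccc5)cc4O[C@H](c4cc(OCc5ccccc5)c(OCc5ccccc5)c(OCc5ccccc5)c4)[C@@H]3O)c2O[C@H](c2cc(OCc3ccccc3)c(OCc3ccccc3)c(OCc3ccccc3)c2)[C@@H]1O | intermediate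
14 | 3,5-bis(benzyloxy)-2-(dimethoxymethyl)phenol | COC(OC)c1c(O)cc(OCc2ccccc2)cc1OCc1ccccc1 | intermediate
15 | (E)-3,5-bis(benzyloxy)-6-(methoxymethylidene)cyclohexa-2,4-dien-1-one (reacts as its O-protonated ion pair) | CO/C=C1/C(=O)C=C(OCc2ccccc2)C=C1OCc1ccccc1 | intermediate
16 | (2R,3R,4S)-4β-methoxy-5,7,3',4',5'-penta-O-benzyl-epigallocatechin 3-O-[3,4,5-tris(benzyloxy)benzoate] | O=C(O[C@@H]1[C@@H](OC)c2c(OCc3ccccc3)cc(OCc3ccccc3)cc2O[C@@H]1c1cc(OCc2ccccc2)c(OCc2ccccc2)c(OCc2ccccc2)c1)c1cc(OCc2ccccc2)c(OCc2ccccc2)c(OCc2ccccc2)c1 | intermediate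
17 | 5,7,3',4',5'-penta-O-benzyl-3-O-(tri-O-benzylgalloyl)epigallocatechin-(4β→8)-5,7,3',4'-tetra-O-benzylepicatechin | O=C(O[C@@H]1[C@@H](c2c(OCc3ccccc3)cc(OCc3ccccc3)c3c2O[C@H](c2ccc(OCc4ccccc4)c(OCc4ccccc4)c2)[C@H](O)C3)c2c(OCc3ccccc3)cc(OCc3ccccc3)cc2O[C@@H]1c1cc(OCc2ccccc2)c(OCc2ccccc2)c(OCc2ccccc2)c1)c1cc(OCc2ccccc2)c(OCc2ccccc2)c(OCc2ccccc2)c1 | intermediate
18 | 22-fold O-benzylated tetramer: the target with every phenolic OH as a benzyl ether and the three 3-OH free | O=C(O[C@@H]1[C@@H](c2c(OCc3ccccc3)cc(OCc3ccccc3)c3c2O[C@H](c2ccc(OCc4ccccc4)c(OCc4ccccc4)c2)[C@H](O)C3)c2c(OCc3ccccc3)cc(OCc3ccccc3)c([C@H]3c4c(OCc7ccccc7)cc(OCc7ccccc7)c([C@H]5c6c(OCc7ccccc7)cc(OCc7ccccc7)cc6O[C@H](c6cc(OCc7ccccc7)c(OCc7ccccc7)c(OCc7ccccc7)c6)[C@@H]5O)c4O[C@H](c4cc(OCc7ccccc7)c(OCc7ccccc7)c(OCc7ccccc7)c4)[C@@H]3O)c2O[C@@H]1c1cc(OCc2ccccc2)c(OCc2ccccc2)c(OCc2ccccc2)c1)c1cc(OCc2ccccc2)c(OCc2ccccc2)c(OCc2ccccc2)c1 | intermediate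
19 | CNP0305998.1 | O=C(O[C@@H]1[C@@H](c2c(O)cc(O)c3c2O[C@H](c2ccc(O)c(O)c2)[C@H](O)C3)c2c(O)cc(O)c([C@H]3c4c(O)cc(O)c([C@H]5c6c(O)cc(O)cc6O[C@H](c6cc(O)c(O)c(O)c6)[C@@H]5O)c4O[C@H](c4cc(O)c(O)c(O)c4)[C@@H]3O)c2O[C@@H]1c1cc(O)c(O)c(O)c1)c1cc(O)c(O)c(O)c1 | target

**Summary and risks**

Total step count: 11. Longest linear sequence: 6 steps (9 → 10 → 11 → 12 → 13 → 18 → 19).

Steps most likely to fail:

Step 9 (labelled step, the riskiest). What may go wrong:
- The enol ester may add in a stepwise cationic manner, so that bond rotation or acyloxonium capture erodes the 2,3-cis relationship.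
- The chiral anion may fail to discriminate the two alkene faces.
- The alkene polarity may reverse, so that O1 bonds to the acyloxy carbon.
- The electron-rich acetal may condense with itself instead of being intercepted by the alkene.

Fallback with known chemistry, setting out from 10 and 3: Steglich esterification (EDC·HCl, DMAP, CH2Cl2) should give octa-O-benzyl-(−)-epigallocatechin 3-O-gallate F1. DDQ oxidation of F1 in the presence of methanol (CH2Cl2, rt) should install the 4β-methoxy group and so give 16. The route is rejoined at 16, which is carried to 17 under the stage (b) conditions of step 9. This fallback takes ring C of unit 3 from the chiral pool instead of building it.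

Step 8. What may go wrong: hydride abstraction by DDQ at the interflavan diarylmethine or further oxidation of the electron-rich dimer, leading to cleavage or a mixture of oxidised sites. Fallback by orthogonal activation, setting out from 11: BF3·OEt2 and 2,6-dimethylbenzenethiol (CH2Cl2, −78 °C) should exchange the ether for a thioether and give 4β-(2,6-dimethylphenylthio)-penta-O-benzyl-epigallocatechin F2. A second portion of 11 is then coupled with F2 under BF3·OEt2, which activates the C4–O bond but not the C4–S bond, to give the deca-O-benzyl dimer 4β-thioether F3. Soft activation of F3 with I2 and Ag2O in the presence of 17 (CH2Cl2, −78 to 0 °C) should give 18 directly, where the route is rejoined.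

Step 10. What may go wrong: the bulky dimeric cation may react slowly at the hindered C8 of unit 3, so that self-condensation of 13 through its own free C8 and attack at C6 positions compete. Fallback by stepwise chain extension with the monomeric electrophile, setting out from 17 and 11: TMSOTf-mediated coupling of 17 with 11 (CH2Cl2, −78 °C) should give the protected trimer epigallocatechin-(4β→8)-epigallocatechin gallate-(4β→8)-epicatechin F4. A second coupling of F4 with 11 under the same conditions should give 18, where the route is rejoined. The smaller cation reaches C8 more easily, and its self-condensation products are far lighter than the product and can be separated.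

Further compounds
F1 | step 9 | octa-O-benzyl-(−)-epigallocatechin 3-O-gallate | O=C(O[C@@H]1Cc2c(OCc3ccccc3)cc(OCc3ccccc3)cc2O[C@@H]1c1cc(OCc2ccccc2)c(OCc2ccccc2)c(OCc2ccccc2)c1)c1cc(OCc2ccccc2)c(OCc2ccccc2)c(OCc2ccccc2)c1
F2 | step 8 | 4β-(2,6-dimethylphenylthio)-5,7,3',4',5'-penta-O-benzyl-epigallocatechin | Cc1cccc(C)c1S[C@H]1c2c(OCc3ccccc3)cc(OCc3ccccc3)cc2O[C@H](c2cc(OCc3ccccc3)c(OCc3ccccc3)c(OCc3ccccc3)c2)[C@@H]1O
F3 | step 8 | deca-O-benzyl-epigallocatechin-(4β→8)-epigallocatechin with a 4β-(2,6-dimethylphenylthio) group on the lower unit | Cc1cccc(C)c1S[C@H]1c2c(OCc3ccccc3)cc(OCc3ccccc3)c([C@H]3c4c(OCc5ccccc5)cc(OCc5ccccc5)cc4O[C@H](c4cc(OCc5ccccc5)c(OCc5ccccc5)c(OCc5ccccc5)c4)[C@@H]3O)c2O[C@H](c2cc(OCc3ccccc3)c(OCc3ccccc3)c(OCc3ccccc3)c2)[C@@H]1O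
F4 | step 10 | 17-fold O-benzylated trimer epigallocatechin-(4β→8)-epigallocatechin 3-O-gallate-(4β→8)-epicatechin | O=C(O[C@@H]1[C@@H](c2c(OCc3ccccc3)cc(OCc3ccccc3)c3c2O[C@H](c2ccc(OCc4ccccc4)c(OCc4ccccc4)c2)[C@H](O)C3)c2c(OCc3ccccc3)cc(OCc3ccccc3)c([C@H]3c4c(OCc7ccccc7)cc(OCc7ccccc7)cc4O[C@H](c4cc(OCc7ccccc7)c(OCc7ccccc7)c(OCc7ccccc7)c4)[C@@H]3O)c2O[C@@H]1c1cc(OCc2ccccc2)c(OCc2ccccc2)c(OCc2ccccc2)c1)c1cc(OCc2ccccc2)c(OCc2ccccc2)c(OCc2ccccc2)c1
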